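The numbers in the tables are simulated with made-up constants, noise included.

A small charge of initiator, 5.00% of the free monomer in both birch and oak, gave me something to freeze. I supposed that the living ends, once lit, held their number, so that ln f, with f the fraction of charged free monomer left, fell on a straight line after a lag.

| flask | free monomer | initiator | remark | time |
|---|---|---|---|---|
| Friday's | 0.050 M | 5 mM | run made earlier |  |
| Wednesday's | 0.20 M | 5 mM | run made earlier |  |
| birch | 0.10 M | 5.0 mM |  | 6.0 min |
| oak | 0.10 M | 5.0 mM |  | 2.0 min |

- Friday's (time / s: monomer in chains / %, free monomer / %): 10.0: 2.7, 98.0; 12.0: 3.2, 98.1; 20.0: 8.4, 92.3; 25.0: 12.3, 85.8; 40.0: 24.9, 73.6; 60.0: 39.8, 58.0; 90.0: 58.9, 37.6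
- Wednesday's (time / s: monomer in chains / %, free monomer / %): 10.0: 6.8, 92.5; 15.0: 12.8, 85.7; 25.0: 26.0, 71.3; 40.0: 45.4, 54.2; 60.0: 64.6, 35.2; 80.0: 76.5, 23.4; 90.0: 79.1, 18.0

(standard deviation of a reading: 1 percentage point)

1. which of the two ends with the higher amount of monomer in chains, in percent of the free monomer charged ("neither" if they lie within 2 percentage points) (birch / oak / neither)
2. monomer in chains at the end, in percent of the free monomer charged, birch
3. monomer in chains at the end, in percent of the free monomer charged, oak



Between 60.0 s and 90.0 s, ln f fell at 0.0144 s⁻¹ in Friday's run and at 0.0224 s⁻¹ in Wednesday's, faster in the richer run. Traced back to the full charge, these two lines gave lags of 22.3 s and 13.3 s. That gave me two extreme oaks I could solve in my head. Friday's line put oak's end at f = 24.4%, and Wednesday's line put it at f = 9.20%. Oak's charge is twice Friday's and half Wednesday's, so I placed it midway. For oak and birch I took the mean of the two slopes as the late rate, the pseudo-first-order constant of free monomer once the ends stand: 0.0184 s⁻¹. The mean lag was 17.8 s. My reckoning then gave f = 15.2% for oak and 0.184% for birch. These figures are free monomer, not monomer in chains, and at 90.0 s the two columns summed to 96.5% in Friday's run and 97.1% in Wednesday's, so I expected monomer in chains somewhat under 84.8% for oak and 99.8% for birch.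

The forecast said birch, with 98% for birch and 85% for oak, on runs whose trend “points to slow initiation that consumes monomer, followed by living growth”.

The flask gave 98.3% for birch and 83.4% for oak, so birch ended higher, as the forecast said.

    free monomer + initiator → living end + monomer in chains (k = 0.300 L mol⁻¹ s⁻¹)
    free monomer + living end → monomer in chains + living end, rate k2*[living end]*[free monomer] (k = 5.30 L mol⁻¹ s⁻¹)
    initiator + monomer in chains → spent initiator (k = 0.500 L mol⁻¹ s⁻¹)

Free monomer left at the end was 15% in oak and 0.18% in birch, against my 15.2% and 0.184%. The neighbour of birch was charged with 0.025 M of free monomer, half Friday's charge, and ran the same 6.0 min. Its charge lies two halvings below birch's, the same span as from Wednesday's charge to Friday's, so I moved 0.0184 s⁻¹ and 17.8 s by the gaps between those two runs, which gave a late rate of 0.0105 s⁻¹ and a lag of 26.8 s, hence f = 3.02%. That neighbour ended with 1.8% of its free monomer left, 88.2% in chains and 10.0% as spent initiator.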